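## Retrosynthetic overview

- Ring A (the dibromo ring) is numbered C1 (OH), C2 (O–aryl), C3 (Br), C5 (Br). Its ether carbon C2 lies between C1–OH and C3–Br, which is the pattern of C2 of a cyclohexane-1,3-dione whose two carbonyls become OH and Br.
- The C5 bromine is cut first, as an electrophilic bromination para to the ether oxygen with both phenols masked as sulfonates. The C3 bromine and the aromaticity of ring A are then traced back to 2-aryloxycyclohexane-1,3-dione 7, through β-bromo enone 8.
- Dione 7 is opened at the C2–C1 bond (ether carbon to future hydroxyl carbon) by an intramolecular Claisen disconnection, giving keto ester 6.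
- Keto ester 6 comes from O-alkylation of 4,5,6-tribromoguaiacol 2 with bromomethyl ketone 5.
- Ring order: ring B (the tribromo ring) is a bought arene that is brominated at the start; ring A is closed second as a carbocycle and aromatised late.

Key step: step 4

Remarks: the target has no stereocentre, so none has to be set. Dione 7 is drawn as the diketone although it should exist mainly as its enol. Salts that differ from a numbered compound only by a proton (phenoxides, enolates) are not numbered separately.

## Route

Step 1
Reactants: 1 guaiacol (2-methoxyphenol)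
Product: 2 2,3,4-tribromo-6-methoxyphenol (4,5,6-tribromoguaiacol)
Conditions: Br2 (3.1 equiv), AcOH, 15 °C → rt; aq NaHSO3
Reagents that add atoms: bromine, BrBr
Why: Electrophilic aromatic bromination should stop at the tribromide, because OH directs to its para and ortho positions and OMe to its para position, while the last C–H (ortho to OMe only, meta to OH, flanked by OMe and Br) is far less reactive.

Step 2
Reactants: 3 methyl 5-chloro-5-oxopentanoate
Product: 5 methyl 6-bromo-5-oxohexanoate, via methyl 6-diazo-5-oxohexanoate 4 (not isolated)
Conditions: TMSCHN2 (2 equiv), MeCN/THF, 0 °C → rt; then 48% aq HBr, 0 °C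
Reagents that add atoms: trimethylsilyldiazomethane, C[Si](C)(C)C=[N+]=[N-]; hydrogen bromide, Br
Why: Acylation of the diazoalkane by the acid chloride (first stage of an Arndt–Eistert sequence) gives the diazoketone, which HBr protonates at carbon so that bromide displaces dinitrogen; this gives the bromomethyl ketone regiospecifically and leaves the methyl ester untouched.

Step 3
Reactants: 2 2,3,4-tribromo-6-methoxyphenol; 5 methyl 6-bromo-5-oxohexanoate
Product: 6 methyl 5-oxo-6-(2,3,4-tribromo-6-methoxyphenoxy)hexanoate
Conditions: K2CO3 (1.5 equiv), DMF, rt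
Reagents that add atoms: none
Why: Williamson ether synthesis; carbonate fully deprotonates the acidic tribromophenol and an α-bromo ketone is a very reactive SN2 electrophile at a primary carbon, so the doubly ortho-substituted phenoxide should still alkylate cleanly on oxygen.

Step 4
Reactants: 6 methyl 5-oxo-6-(2,3,4-tribromo-6-methoxyphenoxy)hexanoate
Product: 7 2-(2,3,4-tribromo-6-methoxyphenoxy)cyclohexane-1,3-dione
Conditions: KOtBu (2.2 equiv), THF (0.03 M), 0 °C → rt; then 1 M HCl
Reagents that add atoms: none
Why: tert-Butoxide deprotonates the aryloxy-bearing C6 methylene, the most acidic ketone α-position, and the ketone enolate adds to the ester carbonyl and expels methoxide (intramolecular Claisen, Dieckmann-type), forming the C6–C1 bond that becomes the bond between the ether carbon and the hydroxyl-bearing carbon of ring A. The closest known reaction type is the base-mediated cyclisation of 5-oxoalkanoates to 2-substituted cyclohexane-1,3-diones. The six-membered carbocycle closes in a 6-(enolendo)-exo-trig mode, which is favoured for enolates. No stereocentre is formed, since C2 of the product belongs to an enolised 1,3-dione. The step needs site selectivity, and the chain length secures it: the C4 enolate or the ester enolate could close only four-membered rings, and deprotonation of the acidic dione by the second equivalent of base pulls the equilibrium to the product. High dilution and a non-nucleophilic alkoxide should hold back intermolecular condensation and retro-Claisen opening, and the aryl bromides and the aryl methyl ether are inert to KOtBu at room temperature.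

Step 5
Reactants: 7 2-(2,3,4-tribromo-6-methoxyphenoxy)cyclohexane-1,3-dione
Product: 8 3-bromo-2-(2,3,4-tribromo-6-methoxyphenoxy)cyclohex-2-en-1-one
Conditions: (COBr)2 (1.2 equiv), DMF (cat.), CH2Cl2, 0 °C → rt
Reagents that add atoms: oxalyl bromide, O=C(Br)C(=O)Br
Why: The enol oxygen is activated by the Vilsmeier-type bromoiminium salt formed from oxalyl bromide and DMF and is replaced by bromide through addition–elimination, the standard conversion of a 1,3-dione into a β-bromo enone; the symmetry of 7 allows only one product.

Step 6
Reactants: 8 3-bromo-2-(2,3,4-tribromo-6-methoxyphenoxy)cyclohex-2-en-1-one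
Product: 11 3-bromo-2-(2,3,4-tribromo-6-methoxyphenoxy)phenol, via C6 sulfilimine adduct 9 (not isolated), via cyclohexa-2,5-dienone tautomer 10 (not isolated)
Conditions: LiHMDS (1.1 equiv), THF, –78 °C; then PhS(Cl)=NtBu (1.2 equiv), –78 °C → rt; aq NH4Cl
Reagents that add atoms: none
Why: Mukaiyama dehydrogenation: the kinetic α'-lithium enolate at C6 attacks the sulfur of N-tert-butylbenzenesulfinimidoyl chloride, adduct 9 loses N-tert-butylbenzenesulfenamide by syn-elimination through a five-membered transition state, and dienone 10, a keto tautomer of the phenol, aromatises on work-up; no oxidant that could attack the phenol and no transition metal that could insert into a C–Br bond is present.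

Step 7
Reactants: 11 3-bromo-2-(2,3,4-tribromo-6-methoxyphenoxy)phenol
Product: 12 3,4,5-tribromo-2-(2-bromo-6-hydroxyphenoxy)phenol
Conditions: BBr3 (3 equiv), CH2Cl2, –78 °C → rt; H2O
Reagents that add atoms: none
Why: Lewis-acid cleavage of the aryl methyl ether (bromide attacks the methyl group of the boron-bound ether) frees the ring B phenol while the diaryl ether and all C–Br bonds stay intact, and it removes the only strong activating group of ring B before the last bromination.

Step 8
Reactants: 12 3,4,5-tribromo-2-(2-bromo-6-hydroxyphenoxy)phenol
Product: 13 3-bromo-2-[2,3,4-tribromo-6-(methanesulfonyloxy)phenoxy]phenyl methanesulfonate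
Conditions: MsCl (2.5 equiv), Et3N (3 equiv), CH2Cl2, 0 °C
Reagents that add atoms: methanesulfonyl chloride, CS(=O)(=O)Cl
Why: O-Sulfonylation turns each OH from a strong ortho/para director into a weakly deactivating group, so that the bridging ether oxygen is the only donor left to direct the coming bromination.

Step 9
Reactants: 13 3-bromo-2-[2,3,4-tribromo-6-(methanesulfonyloxy)phenoxy]phenyl methanesulfonate
Product: 14 3,5-dibromo-2-[2,3,4-tribromo-6-(methanesulfonyloxy)phenoxy]phenyl methanesulfonate
Conditions: NBS (1.05 equiv), TFA/conc. H2SO4 (4:1), rt
Reagents that add atoms: N-bromosuccinimide, O=C1CCC(=O)N1Br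
Why: Electrophilic aromatic bromination with acid-activated NBS, a system that brominates deactivated arenes, should go to C5 of ring A, the only free position para to the ether oxygen; C4 and C6 are directed only by the bromine and the sulfonate, and the single C–H of ring B lies between a sulfonate and a bromine on a ring carrying three bromines.

Step 10
Reactants: 14 3,5-dibromo-2-[2,3,4-tribromo-6-(methanesulfonyloxy)phenoxy]phenyl methanesulfonate
Product: 15 3,5-dibromo-2-(2,3,4-tribromo-6-hydroxyphenoxy)phenol (target)
Conditions: KOH (6 equiv), MeOH/THF/H2O, 60 °C; then 1 M HCl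
Reagents that add atoms: none
Why: Basic hydrolysis of the two aryl methanesulfonates (attack at sulfur or E1cB loss of sulfene, both eased by the electron-poor aryloxide leaving groups) frees both phenols, and unactivated aryl bromides and the diaryl ether should not react with hydroxide under these conditions.

## Compound list

1 | guaiacol (2-methoxyphenol) | COc1ccccc1O | starting material
2 | 2,3,4-tribromo-6-methoxyphenol | COc1cc(Br)c(Br)c(Br)c1O | intermediate
3 | methyl 5-chloro-5-oxopentanoate | COC(=O)CCCC(=O)Cl | starting material
4 | methyl 6-diazo-5-oxohexanoate (not isolated) | COC(=O)CCCC(=O)C=[N+]=[N-] | intermediate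
5 | methyl 6-bromo-5-oxohexanoate | COC(=O)CCCC(=O)CBr | intermediate
6 | methyl 5-oxo-6-(2,3,4-tribromo-6-methoxyphenoxy)hexanoate | COC(=O)CCCC(=O)COc1c(OC)cc(Br)c(Br)c1Br | intermediate
7 | 2-(2,3,4-tribromo-6-methoxyphenoxy)cyclohexane-1,3-dione | O=C1CCCC(=O)C1Oc1c(OC)cc(Br)c(Br)c1Br | intermediate
8 | 3-bromo-2-(2,3,4-tribromo-6-methoxyphenoxy)cyclohex-2-en-1-one | O=C1CCCC(Br)=C1Oc1c(OC)cc(Br)c(Br)c1Br | intermediate
9 | 3-bromo-6-(N-tert-butyl-S-phenylsulfinimidoyl)-2-(2,3,4-tribromo-6-methoxyphenoxy)cyclohex-2-en-1-one (not isolated; mixture of diastereomers, of no consequence) | O=C1C(CCC(Br)=C1Oc1c(OC)cc(Br)c(Br)c1Br)S(=NC(C)(C)C)c1ccccc1 | intermediate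
10 | 3-bromo-2-(2,3,4-tribromo-6-methoxyphenoxy)cyclohexa-2,5-dien-1-one (not isolated) | O=C1C=CCC(Br)=C1Oc1c(OC)cc(Br)c(Br)c1Br | intermediate
11 | 3-bromo-2-(2,3,4-tribromo-6-methoxyphenoxy)phenol | Oc1cccc(Br)c1Oc1c(OC)cc(Br)c(Br)c1Br | intermediate
12 | 3,4,5-tribromo-2-(2-bromo-6-hydroxyphenoxy)phenol | Oc1cccc(Br)c1Oc1c(O)cc(Br)c(Br)c1Br | intermediate
13 | 3-bromo-2-[2,3,4-tribromo-6-(methanesulfonyloxy)phenoxy]phenyl methanesulfonate | CS(=O)(=O)Oc1cccc(Br)c1Oc1c(OS(C)(=O)=O)cc(Br)c(Br)c1Br | intermediate
14 | 3,5-dibromo-2-[2,3,4-tribromo-6-(methanesulfonyloxy)phenoxy]phenyl methanesulfonate | CS(=O)(=O)Oc1cc(Br)cc(Br)c1Oc1c(OS(C)(=O)=O)cc(Br)c(Br)c1Br | intermediate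
15 | 3,5-dibromo-2-(2,3,4-tribromo-6-hydroxyphenoxy)phenol | Oc1cc(Br)cc(Br)c1Oc1c(O)cc(Br)c(Br)c1Br | target

## Step count and risks

Total step count: 10. Longest linear sequence: 9 steps (steps 1 and 3–10 from guaiacol; equally steps 2–10 from the acid chloride).

Steps most likely to fail:

1. Step 4 (key Claisen cyclisation). Intermolecular aldol or Claisen condensation may outrun ring closure, or alkoxide may reopen the product ring. Fallback without any enolate, setting out from phenol 2 and returning at dione 7: commercial cyclohexane-1,3-dione is converted by diazo transfer (4-acetamidobenzenesulfonyl azide, Et3N, MeCN) into 2-diazocyclohexane-1,3-dione F1. F1 is then decomposed with Rh2(OAc)4 (1 mol %) in 1,2-dichloroethane at 80 °C in the presence of 2, so that the rhodium carbenoid inserts into the phenol O–H bond and gives 7 directly.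

2. Step 6 (dehydrogenation to the phenol). Deprotonation may go astray (γ-deprotonation, attack of the amide base at the bromine-bearing enone carbon), or proton transfer from product to enolate may stall the conversion. Fallback without strong base, setting out from bromo enone 8 and returning at phenol 11: α'-bromination with CuBr2 in refluxing EtOAc/CHCl3 should give racemic 3,6-dibromo-2-(2,3,4-tribromo-6-methoxyphenoxy)cyclohex-2-en-1-one F2. Dehydrobromination of F2 with Li2CO3/LiBr in DMF at 120 °C should give dienone 10, which tautomerises to 11.

3. Step 9 (last bromination). Substitution on the deactivated ring A may be sluggish, so that site selectivity erodes or more than one bromine enters. Fallback under steric instead of electronic control, setting out from bis-mesylate 13 and returning at 14: C–H borylation with B2pin2, [Ir(OMe)(cod)]2 and 4,4'-di-tert-butyl-2,2'-bipyridine in THF at 80 °C should borylate C5 of ring A, the only C–H in the molecule without an ortho substituent. This gives 3-bromo-5-(4,4,5,5-tetramethyl-1,3,2-dioxaborolan-2-yl)-2-[2,3,4-tribromo-6-(methanesulfonyloxy)phenoxy]phenyl methanesulfonate F3, and CuBr2 (3 equiv) in MeOH/H2O/THF at 80 °C then replaces the boryl group by bromine to give 14.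

## Further compounds

F1 | step 4 | 2-diazocyclohexane-1,3-dione | [N-]=[N+]=C1C(=O)CCCC1=O
F2 | step 6 | 3,6-dibromo-2-(2,3,4-tribromo-6-methoxyphenoxy)cyclohex-2-en-1-one (racemic) | O=C1C(Br)CCC(Br)=C1Oc1c(OC)cc(Br)c(Br)c1Br
F3 | step 9 | 3-bromo-5-(4,4,5,5-tetramethyl-1,3,2-dioxaborolan-2-yl)-2-[2,3,4-tribromo-6-(methanesulfonyloxy)phenoxy]phenyl methanesulfonate | CS(=O)(=O)Oc1cc(B2OC(C)(C)C(C)(C)O2)cc(Br)c1Oc1c(OS(C)(=O)=O)cc(Br)c(Br)c1Br
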